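## Structural features

The target is a flavonol (rings A and C fused, ring B a 4-methoxyphenyl group at C2, hydroxyls at C3, C5 and C7) whose C8 is joined through one methylene carbon to D1 of a hexasubstituted phloroglucinol ring D. Ring D carries hydroxyls at D2 and D4 on either side of a 3-(4-hydroxyphenyl)propanoyl group at D3, a methyl group at D5 and a methoxy group at D6. There is no stereocentre, so no neighbouring stereocentres have to be related and every selectivity problem is one of position. The fragile parts are the diarylmethane bridge between two phloroglucinol-type rings (acid-promoted retro-Friedel–Crafts cleavage, oxidation), the free polyphenol array (air, base), the enolizable aryl ketone, and the two aryl methyl ethers (C4' and D6) that must outlast the final dealkylation. The real difficulty is to place the bridge at C8 and not at C6 of the 5,7-dioxygenated ring A, and to tell apart three oxygens on each phloroglucinol ring (ring A: O1 inside the pyranone, O5 beside the carbonyl, O7 free; ring D: only the D6 oxygen methylated). The key step uses the fact that C8 lies between the oxygen on C8a (the later O1) and the oxygen on C7. This 2-alkylresorcinol unit has the polarity of a siloxyalkyne O–C≡C–CH2, whose alkyne carbons become C7 and C8, while the carbonyl carbon of a ring-opened 3-alkoxycyclobutenone becomes C8a and its alkoxy carbon becomes C5. Ring A is therefore assembled around C8, and its three oxygens are born as free hydroxyl (O1), silyl ether (O7) and ethyl ether (O5).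

## Logic of the disconnections

**31 from 30.** The last cut removes three O–benzyl bonds (D2, D4, side-chain phenol) and the O–ethyl bond at C5. They fall together because one boron Lewis acid can pass the benzyl groups to a cation scavenger and take the ethyl group through chelation with the C4 carbonyl. The gain is that the polyphenol exists only in the last flask. The demand is that the unchelated methyl ethers at C4' and D6 and the bridge survive.

**30 from 29.** The O7–Si bond is cut one step earlier with fluoride, so that the silyl ether never meets the boron halide. The gain is a final step that breaks only carbon–oxygen bonds. The demand is a buffered fluoride source that leaves the flavonol alone.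

**29 from 27.** The C3–O bond is cut, which returns a plain flavone. The oxygen is added by epoxidation of C2=C3 and acid isomerization (through 28) only after the ring D ketone is present, because then both rings at the bridge carry an acceptor and resist the oxidant. The demand is that the oxidant prefers the enol-ether-like C2=C3 bond to arenes and benzylic positions.

**27 from 24 and 25.** The D3–acyl bond is cut. This removes the whole dihydrochalcone arm as 25 and leaves D3 as the only unsubstituted carbon of ring D, activated by three oxygens. The ketone must come this late because it would not survive the carbanion chemistry that makes 11. The forward acylation (through 26) must spare benzyl and silyl ethers and prefer D3 to C6 of ring A, which the pyranone carbonyl deactivates and the silyl group shields.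

**24 from 18 and 19.** Ring C is opened at C4–C4a (acylation) and at O1–C2 (conjugate addition), through 22, 21 and 20. Tying the three-carbon unit to O1 first means the acylation can reach only C4a, the one free position ortho to O1, so the ring closes on the bridge side by necessity. The gain is that C2, C3, C4 and ring B all come from 19. The demand is an ester (20, 21) removable without hydroxide, because a silyl ether is present, and a closure (through 23) that tolerates a mixture of alkene isomers.

**18 from 11 and 13.** This is the strategic cut: the C8–C8a and C6–C7 bonds, with C4a–C8a re-formed in the same operation (through 14, 15, 16 and 17). It converts the hardest problem, a 2-alkylated phloroglucinol with three different oxygens, into two small pieces of opposite polarity at a stage where no phenol, ketone or flavone is present. The demand is a single orientation of the alkyne and the absence of hydroxyl groups in both partners.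

**13 from 12.** Two bonds of the four-membered ring are cut ([2+2] retron), leaving 12 and a two-carbon acyl unit. The gain is a one-step preparation from commercial pieces. The demand is the polarity-controlled orientation that puts the ethoxy group at C3.

**11 from 8.** The alkyne is traced to an ester: the oxygen-bearing alkyne carbon is the ester carbonyl carbon, the second is introduced as a dihalocarbenoid (through 9 and 10), and the O–Si bond is formed last. The gain is a stable ester as precursor of a sensitive ynol ether. The demand is that addition to the ester carbonyl outruns enolization at the benzylic position.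

**8 from 6.** The bond between the benzylic carbon and the carboxyl carbon is cut (through 7), a one-carbon homologation of an aldehyde. It is chosen because it never passes through a benzylic cation or halide, which this electron-rich ring with a free position would not tolerate. The gain is an aldehyde as precursor. The demand is a nucleophile strong enough for a hindered, deactivated formyl group.

**6 from 1.** The O–methyl bond, two O–benzyl bonds and the C–formyl bond are cut in turn (5, 3; intermediates 4 and 2). Formylation of symmetrical 1 has only one outcome. The aldehyde then differentiates the hydroxyls: the para one and the less hindered ortho one are benzylated, and the chelated one between formyl and methyl is left for methylation. The demand is the site selectivity of the second benzylation.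

## Other disconnections considered

**Alternative 1:** The cut is made in ring A at C8–C8a and C4a–C5, so that ring A is grown onto a preformed pyranone. The partners are 3-(benzyloxy)-5-bromo-2-(4-methoxyphenyl)-4H-pyran-4-one A3 and the 1-methoxy-1,3-bis(trimethylsiloxy)diene A2, which carries the complete benzyl-protected ring D unit (ketone included) on its terminal carbon. In the forward step Me3SiOTf would activate the carbonyl of A3, the substituted diene terminus would add to C6 (C8–C8a), the ketene acetal carbon would acylate C5 (C4a–C5), and loss of HBr and methanol would aromatize ring A to the 5,7-dihydroxyflavone A1.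
- In its favour: rings B and C and the C3 oxygen are present from the start, which is better than the chosen plan with its separate ring C closure and C3 hydroxylation. A1 needs little more than hydrogenolysis, so the end game is shorter. The bridge is fixed at C8 by construction, which equals the chosen plan.
- Against it here: A2 must be made by double enolization and silylation in the presence of the enolizable ring D ketone, which would compete there and again under the Lewis acid. The more hindered diene terminus must attack a weakly electrophilic pyranone. After the first bond the ring oxygen can leave by β-elimination instead of the ring closing. Acylation at a bromine-bearing carbon followed by loss of HBr is an ionic cascade with several branch points and no close model.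
- Comparison: on structure it is equal (C8) or better (C3–O). On mechanism it is less predictable than a pericyclic cascade steered by one polarization. On step economy it would be better after the key step, at the price of carrying the whole ring D ketone through enol-silane chemistry.

**Alternative 2:** The cut is made in ring D at D5–D6 and D3–D4 (D1–D6 re-formed): the same benzannulation turned around, so that ring D is built on the finished flavonol. The forward step would heat the cyclobutenone A5, a 3-ethoxycyclobut-2-enone attached through its C4 and one methylene group to C8 of 3,5,7-tri-O-benzylkaempferide A7, with 1-(triisopropylsiloxy)propyne A6. The product would be the ring D phenol A4 (D2 OEt, D4 OSi, D5 CH3, D6 OH).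
- In its favour: the reaction type and its regiochemical logic are those of the chosen step, so the mechanism is on equal ground. D6 emerges as the only free hydroxyl, which makes its methylation unambiguous and is better than the sterically biased bis-benzylation of step 2. The flavonol core with its C3 oxygen would come from A7, so no ring C construction or C3 oxidation is needed, which is again better.
- Against it here: A5 presupposes a carbon substituent at C8 rather than C6 of A7, exactly the positional problem the chosen plan avoids. It then needs a homologated acid chloride and a ketene–ynol ether cycloaddition on that scaffold. The 4-substituted cyclobutenone must open with its substituent turning outward. The thermal cascade would run on the most advanced intermediate. Ring D would still need methylation, acylation at D3 between an ethoxy and a bulky siloxy group, and cleavage of the D2 ethyl ether.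
- Comparison: on structure the chosen plan is stronger (C8 by construction). On mechanism the two are equal. On step economy they are about equal, the alternative being more convergent but later and less certain at C8.

**Alternative 3:** The cut is made in ring C at C3–C4. The precursor is the dialdehyde A9, in which O1 of a salicylaldehyde-type ring A (benzyl ethers at C5 and C7, complete ring D unit at C8) carries a CH(4-methoxyphenyl)CHO group. In the forward step SmI2 would reduce the ring A aldehyde of A9 to a ketyl that adds to the side-chain aldehyde, closing ring C as the 2-arylchromane-3,4-diol A8. The 3,4-cis relation would follow from chelation of both oxygens to samarium, and the 2,3-trans relation from an equatorial aryl group.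
- In its favour: the closure is neutral and mild, which is better for the acid-labile bridge than the Friedel–Crafts closure of step 12. The C3 oxygen arrives with the ring, which is better than a separate hydroxylation. The regiochemistry of ring C is unambiguous, equal to the chosen plan.
- Against it here: three stereocentres are made only to be destroyed. A8 lies four electrons below the flavonol, so two alcohol oxidations and an enolization must follow on a molecule full of electron-rich rings. The ring D aryl ketone is itself reducible by SmI2 and can enter ketyl coupling. A9 contains an α-aryloxy aldehyde prone to enolization and loss of the phenoxide. Most important, the cut leaves the C8 bridge and the differentiation of the ring A oxygens to the synthesis of A9.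
- Comparison: on structure the chosen plan addresses the hard problem and this alternative only the easy ring. On mechanism a ketyl coupling is reliable but meets a competing ketone, whereas the pericyclic cascade has no such competitor. On step economy the redox detour costs steps the chosen plan does not need.

Key step: step 8

**Remarks on the chemistry (assumptions)**
- ArD = 4,6-bis(benzyloxy)-2-methoxy-3-methylphenyl, attached through C1 (= D1); its C2 (OCH3) = D6, C3 (CH3) = D5, C4 (OBn) = D4, C5 (H) = D3, C6 (OBn) = D2. ArDK = ArD carrying a 3-[4-(benzyloxy)phenyl]propanoyl group at D3.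
- The target has no stereocentre. 15 and 28 are racemic and lose their stereocentres; 21–23 are drawn as Z isomers, and any E isomer converges in step 12.
- 25 is taken as a purchasable compound.
- The atom mapping 11 + 13 → 18 (CH2-bearing alkyne carbon = C8, siloxy carbon = C7, ethoxy carbon = C5, ketene carbonyl carbon = C8a) was checked against the target; no structure needed correction.

## Route

**Step 1**
Reactants: 1 2,4,6-trihydroxytoluene
Product: 3 2,4,6-trihydroxy-3-methylbenzaldehyde, via aryl iminium chloride 2 (not isolated)
Conditions: POCl3, DMF, EtOAc, 0 °C → rt; then H2O, 60 °C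
Reagents that add atoms: N,N-dimethylformamide, CN(C)C=O; water, O
Why: Vilsmeier–Haack formylation of a phloroglucinol; the two free ring positions of 1 are equivalent, so only one aldehyde can form, and the first formyl group deactivates the ring against a second.

**Step 2**
Reactants: 3 2,4,6-trihydroxy-3-methylbenzaldehyde
Product: 5 4,6-bis(benzyloxy)-2-hydroxy-3-methylbenzaldehyde, via 4-O-benzyl ether 4 (not isolated)
Conditions: BnBr (2.05 equiv), K2CO3, DMF, 0 °C → rt
Reagents that add atoms: benzyl bromide, BrCc1ccccc1
Why: Williamson etherification under chelation control; the para hydroxyl (most acidic, not hydrogen-bonded) should react first, then the ortho hydroxyl next to C5–H, while the hydroxyl pressed by the C3 methyl group into a hydrogen bond with the formyl group is expected to remain.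

**Step 3**
Reactants: 5 4,6-bis(benzyloxy)-2-hydroxy-3-methylbenzaldehyde
Product: 6 4,6-bis(benzyloxy)-2-methoxy-3-methylbenzaldehyde
Conditions: MeI, K2CO3, DMF, 50 °C
Reagents that add atoms: iodomethane, CI
Why: O-methylation of the remaining chelated phenol; with the other hydroxyls blocked, forcing Williamson conditions can only give the D6 methyl ether.

**Step 4**
Reactants: 6 4,6-bis(benzyloxy)-2-methoxy-3-methylbenzaldehyde
Product: 7 2-{[4,6-bis(benzyloxy)-2-methoxy-3-methylphenyl]methylidene}-1,3-dithiane
Conditions: 2-(trimethylsilyl)-1,3-dithiane, n-BuLi, THF, −30 → 0 °C; then 6, −78 °C → rt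
Reagents that add atoms: 2-(trimethylsilyl)-1,3-dithiane, C[Si](C)(C)C1SCCCS1
Why: Peterson olefination; the lithiated silyl dithiane should add irreversibly even to this electron-rich, doubly ortho-substituted aldehyde, and the adduct loses Me3SiOLi to give a ketene dithioacetal, which is an arylacetic acid at the right oxidation level.

**Step 5**
Reactants: 7 2-{[4,6-bis(benzyloxy)-2-methoxy-3-methylphenyl]methylidene}-1,3-dithiane
Product: 8 methyl 2-[4,6-bis(benzyloxy)-2-methoxy-3-methylphenyl]acetate
Conditions: HgCl2, MeOH/H2O (9:1), 60 °C
Reagents that add atoms: methanol, CO; water, O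
Why: Thiophile-assisted solvolysis of a ketene dithioacetal: protonation at the benzylic carbon gives a dithianyl cation that methanol and water convert into the methyl ester while HgCl2 binds the dithiol; no benzylic cation or halide is involved and benzyl ethers are not affected.

**Step 6**
Reactants: 8 methyl 2-[4,6-bis(benzyloxy)-2-methoxy-3-methylphenyl]acetate
Product: 11 ({3-[4,6-bis(benzyloxy)-2-methoxy-3-methylphenyl]prop-1-yn-1-yl}oxy)tri(propan-2-yl)silane, via lithium dibromoenolate 9 (not isolated), via lithium ynolate 10 (not isolated)
Conditions: CH2Br2, lithium 2,2,6,6-tetramethylpiperidide, THF, −78 °C; LiN(SiMe3)2, −78 → −20 °C; n-BuLi, −78 °C → rt; i-Pr3SiCl, −78 → 0 °C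
Reagents that add atoms: dibromomethane, BrCBr; chlorotri(propan-2-yl)silane, CC(C)[Si](Cl)(C(C)C)C(C)C
Why: Kowalski ester homologation stopped at the ynolate: LiCHBr2 adds to the ester, the dibromoketone is enolized to 9, bromine–lithium exchange and 1,2-shift of the arylmethyl group give 10, and the bulky silyl chloride silylates 10 on oxygen. The doubly ortho-substituted, electron-rich aryl group lowers the acidity of the benzylic hydrogens, so carbonyl addition at −78 °C should outrun enolization.

**Step 7**
Reactants: 12 ethoxyacetylene
Product: 13 3-ethoxycyclobut-2-en-1-one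
Conditions: AcCl, Et3N, Et2O, 0 °C → rt
Reagents that add atoms: acetyl chloride, CC(Cl)=O
Why: [2+2] cycloaddition of ketene, generated in the flask by dehydrochlorination of acetyl chloride, with the ynol ether; the nucleophilic CH carbon of 12 bonds to the ketene carbonyl carbon, which places the ethoxy group at C3.

**Step 8**
Reactants: 11 ({3-[4,6-bis(benzyloxy)-2-methoxy-3-methylphenyl]prop-1-yn-1-yl}oxy)tri(propan-2-yl)silane; 13 3-ethoxycyclobut-2-en-1-one
Product: 18 2-(ArD-methyl)-5-ethoxy-3-[(triisopropylsilyl)oxy]phenol, via vinylketene 14 (not isolated), via vinylcyclobutenone 15 (not isolated), via dienylketene 16 (not isolated), via cyclohexadienone 17 (not isolated)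
Conditions: 11 (1.0 equiv), 13 (1.2 equiv, slow addition), toluene, 80 °C; then 110 °C (sealed tube)
Reagents that add atoms: none
Why: Heating opens 13 by 4π electrocyclic ring opening to vinylketene 14, whose ketene C=C adds 11 in a polar [2+2] step that joins the nucleophilic CH2-bearing alkyne carbon (C8) to the ketene carbonyl carbon (C8a) and the siloxy carbon (C7) to the ketene α-carbon (C6), giving 15. A second 4π opening gives dienylketene 16, which closes the C4a–C8a bond by 6π electrocyclization to 17 and tautomerizes to phenol 18. The closest known reaction type is the Danheiser benzannulation of cyclobutenones with siloxyalkynes, extended here to a 3-alkoxycyclobutenone so that a phloroglucinol pattern results. Ring A is closed by a thermal disrotatory 6π electrocyclization of a dienylketene, a pericyclic closure of a six-membered carbocycle made irreversible by aromatization. No stereocentre is formed, since the centre of 15 is lost on ring opening. The step needs one orientation of the alkyne, which the oxygen-induced polarization of 11 secures, and it needs the ketenes to meet no hydroxyl group, which holds because every other oxygen is an ether; slow addition of 13 keeps the product phenol from competing for 14.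

**Step 9**
Reactants: 19 3-(4-methoxyphenyl)prop-2-ynoic acid
Product: 20 allyl 3-(4-methoxyphenyl)prop-2-ynoate
Conditions: allyl bromide, K2CO3, DMF, rt
Reagents that add atoms: allyl bromide, C=CCBr
Why: O-alkylation of the carboxylate; the allyl ester is chosen because it can later be removed under neutral conditions in the presence of the aryl silyl ether.

**Step 10**
Reactants: 18 2-(ArD-methyl)-5-ethoxy-3-[(triisopropylsilyl)oxy]phenol; 20 allyl 3-(4-methoxyphenyl)prop-2-ynoate
Product: 21 allyl (2Z)-3-{2-(ArD-methyl)-5-ethoxy-3-[(triisopropylsilyl)oxy]phenoxy}-3-(4-methoxyphenyl)prop-2-enoate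
Conditions: K2CO3, DMF, 60 °C
Reagents that add atoms: none
Why: Oxa-Michael addition of the only free phenol (O1) to the β-carbon of the ynoate forms the O1–C2 bond; anti addition should give mainly the Z isomer, and the geometry is of no consequence because both isomers converge in step 12.

**Step 11**
Reactants: 21 allyl (2Z)-3-{2-(ArD-methyl)-5-ethoxy-3-[(triisopropylsilyl)oxy]phenoxy}-3-(4-methoxyphenyl)prop-2-enoate
Product: 22 (2Z)-3-{2-(ArD-methyl)-5-ethoxy-3-[(triisopropylsilyl)oxy]phenoxy}-3-(4-methoxyphenyl)prop-2-enoic acid
Conditions: Pd(PPh3)4 (5 mol %), PhSiH3, CH2Cl2, rt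
Reagents that add atoms: none
Why: Tsuji–Trost deallylation: zerovalent palladium ionizes the allyl ester and the silane reduces the π-allyl complex to propene, which frees the acid without hydroxide or an amine nucleophile, so the silyl ether and the β-aryloxy acrylate are spared.

**Step 12**
Reactants: 22 (2Z)-3-{2-(ArD-methyl)-5-ethoxy-3-[(triisopropylsilyl)oxy]phenoxy}-3-(4-methoxyphenyl)prop-2-enoic acid
Product: 24 8-(ArD-methyl)-5-ethoxy-2-(4-methoxyphenyl)-7-[(triisopropylsilyl)oxy]-4H-chromen-4-one, via mixed anhydride 23 (not isolated)
Conditions: (CF3CO)2O, CH2Cl2, 0 °C → rt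
Reagents that add atoms: none
Why: Intramolecular Friedel–Crafts acylation through the mixed trifluoroacetic anhydride; the acyl group can reach only C4a (six-membered ring closure), which is activated by three oxygens, and the oxygen-stabilized cation lets any E isomer equilibrate. The acid set free is weak and dilute, which should suit the benzyl ethers, the triisopropylsilyl ether and the bridge.

**Step 13**
Reactants: 24 8-(ArD-methyl)-5-ethoxy-2-(4-methoxyphenyl)-7-[(triisopropylsilyl)oxy]-4H-chromen-4-one; 25 3-[4-(benzyloxy)phenyl]propanoic acid
Product: 27 8-(ArDK-methyl)-5-ethoxy-2-(4-methoxyphenyl)-7-[(triisopropylsilyl)oxy]-4H-chromen-4-one, via mixed anhydride 26 (not isolated)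
Conditions: 25, (CF3CO)2O, CH2Cl2, 0 °C; then 24, 0 °C → rt
Reagents that add atoms: none
Why: Friedel–Crafts acylation of an electron-rich arene by a carboxylic trifluoroacetic mixed anhydride; D3 is ortho to two ether oxygens and para to a third with no acceptor on ring D, whereas C6 of ring A is deactivated by the pyranone carbonyl and shielded by the silyl ether, and ring B and C3 are far less nucleophilic.

**Step 14**
Reactants: 27 8-(ArDK-methyl)-5-ethoxy-2-(4-methoxyphenyl)-7-[(triisopropylsilyl)oxy]-4H-chromen-4-one
Product: 29 8-(ArDK-methyl)-5-ethoxy-3-hydroxy-2-(4-methoxyphenyl)-7-[(triisopropylsilyl)oxy]-4H-chromen-4-one, via flavone epoxide 28 (not isolated)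
Conditions: dimethyldioxirane (acetone), CH2Cl2, 0 °C → rt; then TsOH·H2O (cat.), CH2Cl2, rt
Reagents that add atoms: dimethyldioxirane, CC1(C)OO1
Why: Epoxidation of the enol-ether-like C2=C3 bond of the flavone, then acid-catalysed opening at C2 (cation stabilized by O1 and the anisyl group) with loss of H3, gives the 3-hydroxyflavone; the cis-fused epoxide is racemic and both of its stereocentres vanish. Both arenes at the bridge now carry carbonyl groups, which should make them poor substrates for the dioxirane.

**Step 15**
Reactants: 29 8-(ArDK-methyl)-5-ethoxy-3-hydroxy-2-(4-methoxyphenyl)-7-[(triisopropylsilyl)oxy]-4H-chromen-4-one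
Product: 30 8-(ArDK-methyl)-5-ethoxy-3,7-dihydroxy-2-(4-methoxyphenyl)-4H-chromen-4-one
Conditions: Bu4NF, AcOH, THF, 0 °C
Reagents that add atoms: none
Why: Fluoride cleavage of the aryl silyl ether; acetic acid buffers the phenoxide of the acidic 7-hydroxyl so that the flavonol is not exposed to strong base.

**Step 16**
Reactants: 30 8-(ArDK-methyl)-5-ethoxy-3,7-dihydroxy-2-(4-methoxyphenyl)-4H-chromen-4-one
Product: 31 4'''-hydroxytrianguletin
Conditions: BCl3, C6HMe5, CH2Cl2, −78 → 0 °C; then MeOH, aqueous work-up
Reagents that add atoms: none
Why: Lewis-acid dealkylation: the three benzyl groups leave as benzyl cations captured by pentamethylbenzene, and the C5 ethyl group is displaced by chloride from the boron chelate spanning O5 and the C4 carbonyl; the methyl ethers at C4' and D6 have no such assistance and should remain at low temperature.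

## Compound list

1 | 2,4,6-trihydroxytoluene | Cc1c(O)cc(O)cc1O | starting material
2 | [(2,4,6-trihydroxy-3-methylphenyl)methylidene]dimethyliminium chloride | C[N+](C)=Cc1c(O)cc(O)c(C)c1O.[Cl-] | intermediate (not isolated)
3 | 2,4,6-trihydroxy-3-methylbenzaldehyde | Cc1c(O)cc(O)c(C=O)c1O | intermediate
4 | 4-(benzyloxy)-2,6-dihydroxy-3-methylbenzaldehyde | Cc1c(OCc2ccccc2)cc(O)c(C=O)c1O | intermediate (not isolated)
5 | 4,6-bis(benzyloxy)-2-hydroxy-3-methylbenzaldehyde | Cc1c(OCc2ccccc2)cc(OCc2ccccc2)c(C=O)c1O | intermediate
6 | 4,6-bis(benzyloxy)-2-methoxy-3-methylbenzaldehyde | Cc1c(OCc2ccccc2)cc(OCc2ccccc2)c(C=O)c1OC | intermediate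
7 | 2-{[4,6-bis(benzyloxy)-2-methoxy-3-methylphenyl]methylidene}-1,3-dithiane | Cc1c(OCc2ccccc2)cc(OCc2ccccc2)c(C=C2SCCCS2)c1OC | intermediate
8 | methyl 2-[4,6-bis(benzyloxy)-2-methoxy-3-methylphenyl]acetate | COC(=O)Cc1c(OCc2ccccc2)cc(OCc2ccccc2)c(C)c1OC | intermediate
9 | lithium 3-[4,6-bis(benzyloxy)-2-methoxy-3-methylphenyl]-1,1-dibromoprop-1-en-2-olate | [Li]OC(Cc1c(OCc2ccccc2)cc(OCc2ccccc2)c(C)c1OC)=C(Br)Br | intermediate (not isolated)
10 | lithium 3-[4,6-bis(benzyloxy)-2-methoxy-3-methylphenyl]prop-1-yn-1-olate | [Li]OC#CCc1c(OCc2ccccc2)cc(OCc2ccccc2)c(C)c1OC | intermediate (not isolated)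
11 | ({3-[4,6-bis(benzyloxy)-2-methoxy-3-methylphenyl]prop-1-yn-1-yl}oxy)tri(propan-2-yl)silane | CC(C)[Si](C(C)C)(C(C)C)OC#CCc1c(OCc2ccccc2)cc(OCc2ccccc2)c(C)c1OC | intermediate
12 | ethoxyacetylene | CCOC#C | starting material
13 | 3-ethoxycyclobut-2-en-1-one | CCOC1=CC(=O)C1 | intermediate
14 | 3-ethoxybuta-1,3-dien-1-one | C=C(OCC)C=C=O | intermediate (not isolated)
15 | racemic 2-(ArD-methyl)-4-(1-ethoxyethenyl)-3-[(triisopropylsilyl)oxy]cyclobut-2-en-1-one | C=C(OCC)C1C(=O)C(Cc2c(OCc3ccccc3)cc(OCc3ccccc3)c(C)c2OC)=C1O[Si](C(C)C)(C(C)C)C(C)C | intermediate (not isolated)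
16 | 2-(ArD-methyl)-5-ethoxy-3-[(triisopropylsilyl)oxy]hexa-1,3,5-trien-1-one, ketene and ethoxyvinyl groups cis on C3=C4 | C=C(OCC)/C=C(O[Si](C(C)C)(C(C)C)C(C)C)\C(Cc1c(OCc2ccccc2)cc(OCc2ccccc2)c(C)c1OC)=C=O | intermediate (not isolated)
17 | 2-(ArD-methyl)-5-ethoxy-3-[(triisopropylsilyl)oxy]cyclohexa-2,4-dien-1-one | CCOC1=CC(O[Si](C(C)C)(C(C)C)C(C)C)=C(Cc2c(OCc3ccccc3)cc(OCc3ccccc3)c(C)c2OC)C(=O)C1 | intermediate (not isolated)
18 | 2-(ArD-methyl)-5-ethoxy-3-[(triisopropylsilyl)oxy]phenol | CCOc1cc(O)c(Cc2c(OCc3ccccc3)cc(OCc3ccccc3)c(C)c2OC)c(O[Si](C(C)C)(C(C)C)C(C)C)c1 | intermediate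
19 | 3-(4-methoxyphenyl)prop-2-ynoic acid | OC(=O)C#Cc1ccc(OC)cc1 | starting material
20 | allyl 3-(4-methoxyphenyl)prop-2-ynoate | C=CCOC(=O)C#Cc1ccc(OC)cc1 | intermediate
21 | allyl (2Z)-3-{2-(ArD-methyl)-5-ethoxy-3-[(triisopropylsilyl)oxy]phenoxy}-3-(4-methoxyphenyl)prop-2-enoate | C=CCOC(=O)/C=C(\Oc1cc(OCC)cc(O[Si](C(C)C)(C(C)C)C(C)C)c1Cc1c(OCc2ccccc2)cc(OCc2ccccc2)c(C)c1OC)c1ccc(OC)cc1 | intermediate
22 | (2Z)-3-{2-(ArD-methyl)-5-ethoxy-3-[(triisopropylsilyl)oxy]phenoxy}-3-(4-methoxyphenyl)prop-2-enoic acid | OC(=O)/C=C(\Oc1cc(OCC)cc(O[Si](C(C)C)(C(C)C)C(C)C)c1Cc1c(OCc2ccccc2)cc(OCc2ccccc2)c(C)c1OC)c1ccc(OC)cc1 | intermediate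
23 | mixed anhydride of 22 and trifluoroacetic acid | FC(F)(F)C(=O)OC(=O)/C=C(\Oc1cc(OCC)cc(O[Si](C(C)C)(C(C)C)C(C)C)c1Cc1c(OCc2ccccc2)cc(OCc2ccccc2)c(C)c1OC)c1ccc(OC)cc1 | intermediate (not isolated)
24 | 8-(ArD-methyl)-5-ethoxy-2-(4-methoxyphenyl)-7-[(triisopropylsilyl)oxy]-4H-chromen-4-one | COc1ccc(cc1)-c1cc(=O)c2c(OCC)cc(O[Si](C(C)C)(C(C)C)C(C)C)c(Cc3c(OCc4ccccc4)cc(OCc4ccccc4)c(C)c3OC)c2o1 | intermediate
25 | 3-[4-(benzyloxy)phenyl]propanoic acid | OC(=O)CCc1ccc(OCc2ccccc2)cc1 | starting material
26 | 3-[4-(benzyloxy)phenyl]propanoic trifluoroacetic anhydride | FC(F)(F)C(=O)OC(=O)CCc1ccc(OCc2ccccc2)cc1 | intermediate (not isolated)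
27 | 8-(ArDK-methyl)-5-ethoxy-2-(4-methoxyphenyl)-7-[(triisopropylsilyl)oxy]-4H-chromen-4-one | COc1ccc(cc1)-c1cc(=O)c2c(OCC)cc(O[Si](C(C)C)(C(C)C)C(C)C)c(Cc3c(OCc4ccccc4)c(C(=O)CCc4ccc(OCc5ccccc5)cc4)c(OCc4ccccc4)c(C)c3OC)c2o1 | intermediate
28 | racemic cis-fused 2,3-epoxide of 27 (2,3-epoxy-2,3-dihydro-4H-chromen-4-one; one enantiomer drawn) | COc1ccc(cc1)[C@]23O[C@H]2C(=O)c2c(OCC)cc(O[Si](C(C)C)(C(C)C)C(C)C)c(Cc4c(OCc5ccccc5)c(C(=O)CCc5ccc(OCc6ccccc6)cc5)c(OCc5ccccc5)c(C)c4OC)c2O3 | intermediate (not isolated)
29 | 8-(ArDK-methyl)-5-ethoxy-3-hydroxy-2-(4-methoxyphenyl)-7-[(triisopropylsilyl)oxy]-4H-chromen-4-one | COc1ccc(cc1)-c1oc2c(Cc3c(OCc4ccccc4)c(C(=O)CCc4ccc(OCc5ccccc5)cc4)c(OCc4ccccc4)c(C)c3OC)c(O[Si](C(C)C)(C(C)C)C(C)C)cc(OCC)c2c(=O)c1O | intermediate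
30 | 8-(ArDK-methyl)-5-ethoxy-3,7-dihydroxy-2-(4-methoxyphenyl)-4H-chromen-4-one | COc1ccc(cc1)-c1oc2c(Cc3c(OCc4ccccc4)c(C(=O)CCc4ccc(OCc5ccccc5)cc4)c(OCc4ccccc4)c(C)c3OC)c(O)cc(OCC)c2c(=O)c1O | intermediate
31 | 4'''-hydroxytrianguletin, 8-({2,4-dihydroxy-3-[3-(4-hydroxyphenyl)propanoyl]-6-methoxy-5-methylphenyl}methyl)-3,5,7-trihydroxy-2-(4-methoxyphenyl)-4H-chromen-4-one | COc1ccc(-c2oc3c(Cc4c(O)c(C(=O)CCc5ccc(O)cc5)c(O)c(C)c4OC)c(O)cc(O)c3c(=O)c2O)cc1 | target

## Step count and least certain steps

Total: 16 steps. Longest linear sequence: 14 steps (steps 1–6, 8, 10–16); steps 7 and 9 are one-step side branches.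

**Step 8 (key step).** The donor-substituted cyclobutenone may open slowly, the cascade may stall before the second ring opening, and the product phenol may compete with the alkyne for the vinylketene (O-acylation), because ketene generation and phenol formation share one flask. Fallback, setting out from 11 and returning at 18: the same vinylketene 14 is generated at room temperature by 1,4-dehydrochlorination of (2E)-3-ethoxybut-2-enoyl chloride F1 (from the commercial acid and (COCl)2) with Et3N in the presence of 11. The [2+2] adduct 15 is then isolated and heated on its own in dilute toluene, so that ring opening, electrocyclization and tautomerization to 18 occur when no ketene source is left.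

**Step 2.** The site selectivity of the second benzylation may erode (alkylation of the chelated hydroxyl or over-benzylation), since it rests on a steric and hydrogen-bond bias between two ortho hydroxyls. Fallback, from 3 to 5: exhaustive benzylation (BnBr in excess, K2CO3, DMF, 60 °C) gives 2,4,6-tris(benzyloxy)-3-methylbenzaldehyde F2. Chelation-controlled mono-debenzylation with MgBr2·OEt2 (toluene/Et2O) is then expected to remove the ortho benzyl group that is compressed between formyl and methyl, which uses the same steric difference in the opposite sense.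

**Step 6.** Enolization of the arylacetic ester may compete with addition of the carbenoid, and the ynolate may be silylated on carbon, because the benzylic α-hydrogens are more acidic than those of a simple ester. Fallback, from 6 to 11 without an ester: addition of LiC≡CSiMe3 (THF, −78 °C) gives racemic 1-[4,6-bis(benzyloxy)-2-methoxy-3-methylphenyl]-3-(trimethylsilyl)prop-2-yn-1-ol F3. Ionic deoxygenation (Et3SiH, CF3CO2H, CH2Cl2, −20 °C) gives {3-[4,6-bis(benzyloxy)-2-methoxy-3-methylphenyl]prop-1-yn-1-yl}trimethylsilane F4, and K2CO3 in MeOH gives the terminal alkyne 1,5-bis(benzyloxy)-3-methoxy-2-methyl-4-(prop-2-yn-1-yl)benzene F5. Its lithium acetylide (LiN(SiMe3)2) is oxidized with LiOOt-Bu to ynolate 10 and silylated with i-Pr3SiOTf to 11.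

**Step 13.** The bulky acylating agent may fail to enter the position between two benzyloxy groups, or the acid set free may start to remove benzyl groups before acylation is complete. Fallback, from 24 to 27 with a small electrophile first: Vilsmeier–Haack formylation (POCl3, DMF) at D3 gives the aldehyde 8-{[4,6-bis(benzyloxy)-5-formyl-2-methoxy-3-methylphenyl]methyl}-5-ethoxy-2-(4-methoxyphenyl)-7-[(triisopropylsilyl)oxy]-4H-chromen-4-one F6. Addition of {2-[4-(benzyloxy)phenyl]ethyl}magnesium bromide F7 (from the commercial bromide and Mg) at −78 °C gives the racemic secondary alcohol F8, whose new stereocentre is erased by Dess–Martin oxidation to 27.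

**Step 16.** Cleavage of the ethyl ether may be incomplete, the hindered D6 methyl ether may be over-cleaved, or the bridge may be attacked by the acid, because four dealkylations of different rates are asked of one reagent. Fallback, from 30 to 31 in two stages: hydrogenolysis (H2, Pd/C, EtOAc/MeOH) removes the three benzyl groups without any Lewis acid and gives 8-({2,4-dihydroxy-3-[3-(4-hydroxyphenyl)propanoyl]-6-methoxy-5-methylphenyl}methyl)-5-ethoxy-3,7-dihydroxy-2-(4-methoxyphenyl)-4H-chromen-4-one F9. Only the chelated ethyl ether then remains for AlCl3 in MeCN.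

## Further compounds

F1 | step 8 | (2E)-3-ethoxybut-2-enoyl chloride | CCO/C(C)=C/C(Cl)=O
F2 | step 2 | 2,4,6-tris(benzyloxy)-3-methylbenzaldehyde | Cc1c(OCc2ccccc2)cc(OCc2ccccc2)c(C=O)c1OCc1ccccc1
F3 | step 6 | racemic 1-[4,6-bis(benzyloxy)-2-methoxy-3-methylphenyl]-3-(trimethylsilyl)prop-2-yn-1-ol | C[Si](C)(C)C#CC(O)c1c(OCc2ccccc2)cc(OCc2ccccc2)c(C)c1OC
F4 | step 6 | {3-[4,6-bis(benzyloxy)-2-methoxy-3-methylphenyl]prop-1-yn-1-yl}trimethylsilane | C[Si](C)(C)C#CCc1c(OCc2ccccc2)cc(OCc2ccccc2)c(C)c1OC
F5 | step 6 | 1,5-bis(benzyloxy)-3-methoxy-2-methyl-4-(prop-2-yn-1-yl)benzene | C#CCc1c(OCc2ccccc2)cc(OCc2ccccc2)c(C)c1OC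
F6 | step 13 | 8-{[4,6-bis(benzyloxy)-5-formyl-2-methoxy-3-methylphenyl]methyl}-5-ethoxy-2-(4-methoxyphenyl)-7-[(triisopropylsilyl)oxy]-4H-chromen-4-one | COc1ccc(cc1)-c1cc(=O)c2c(OCC)cc(O[Si](C(C)C)(C(C)C)C(C)C)c(Cc3c(OCc4ccccc4)c(C=O)c(OCc4ccccc4)c(C)c3OC)c2o1
F7 | step 13 | {2-[4-(benzyloxy)phenyl]ethyl}magnesium bromide | Br[Mg]CCc1ccc(OCc2ccccc2)cc1
F8 | step 13 | racemic 8-({4,6-bis(benzyloxy)-5-{3-[4-(benzyloxy)phenyl]-1-hydroxypropyl}-2-methoxy-3-methylphenyl}methyl)-5-ethoxy-2-(4-methoxyphenyl)-7-[(triisopropylsilyl)oxy]-4H-chromen-4-one | COc1ccc(cc1)-c1cc(=O)c2c(OCC)cc(O[Si](C(C)C)(C(C)C)C(C)C)c(Cc3c(OCc4ccccc4)c(C(O)CCc4ccc(OCc5ccccc5)cc4)c(OCc4ccccc4)c(C)c3OC)c2o1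
F9 | step 16 | 8-({2,4-dihydroxy-3-[3-(4-hydroxyphenyl)propanoyl]-6-methoxy-5-methylphenyl}methyl)-5-ethoxy-3,7-dihydroxy-2-(4-methoxyphenyl)-4H-chromen-4-one | COc1ccc(cc1)-c1oc2c(Cc3c(O)c(C(=O)CCc4ccc(O)cc4)c(O)c(C)c3OC)c(O)cc(OCC)c2c(=O)c1O
A1 | alternative 1 | 3-(benzyloxy)-5,7-dihydroxy-2-(4-methoxyphenyl)-4H-chromen-4-one carrying at C8 the benzyl-protected ring D methyl group with its D3 ketone | COc1ccc(cc1)-c1oc2c(Cc3c(OCc4ccccc4)c(C(=O)CCc4ccc(OCc5ccccc5)cc4)c(OCc4ccccc4)c(C)c3OC)c(O)cc(O)c2c(=O)c1OCc1ccccc1
A2 | alternative 1 | 1-methoxy-1,3-bis(trimethylsiloxy)penta-1,3-diene carrying the benzyl-protected ring D ketone unit at C5 (double-bond geometry not defined) | COC(O[Si](C)(C)C)=CC(O[Si](C)(C)C)=CCc1c(OCc2ccccc2)c(C(=O)CCc2ccc(OCc3ccccc3)cc2)c(OCc2ccccc2)c(C)c1OC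
A3 | alternative 1 | 3-(benzyloxy)-5-bromo-2-(4-methoxyphenyl)-4H-pyran-4-one | COc1ccc(cc1)-c1occ(Br)c(=O)c1OCc1ccccc1
A4 | alternative 2 | 3,5,7-tris(benzyloxy)-2-(4-methoxyphenyl)-4H-chromen-4-one carrying at C8 the ring D phenol methyl group (D2 OEt, D3 H, D4 OSi(i-Pr)3, D5 CH3, D6 OH) | COc1ccc(cc1)-c1oc2c(Cc5c(O)c(C)c(O[Si](C(C)C)(C(C)C)C(C)C)cc5OCC)c(OCc3ccccc3)cc(OCc3ccccc3)c2c(=O)c1OCc1ccccc1
A5 | alternative 2 | racemic 3,5,7-tris(benzyloxy)-8-[(2-ethoxy-4-oxocyclobut-2-en-1-yl)methyl]-2-(4-methoxyphenyl)-4H-chromen-4-one | COc1ccc(cc1)-c1oc2c(CC3C(=O)C=C3OCC)c(OCc3ccccc3)cc(OCc3ccccc3)c2c(=O)c1OCc1ccccc1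
A6 | alternative 2 | 1-(triisopropylsiloxy)propyne | CC#CO[Si](C(C)C)(C(C)C)C(C)C
A7 | alternative 2 | 3,5,7-tri-O-benzylkaempferide, 3,5,7-tris(benzyloxy)-2-(4-methoxyphenyl)-4H-chromen-4-one | COc1ccc(cc1)-c1oc2cc(OCc3ccccc3)cc(OCc3ccccc3)c2c(=O)c1OCc1ccccc1
A8 | alternative 3 | racemic 2,3-trans-3,4-cis-5,7-bis(benzyloxy)-2-(4-methoxyphenyl)-8-(ring D-methyl)chromane-3,4-diol with the benzyl-protected ring D ketone unit (one enantiomer drawn) | COc1ccc(cc1)[C@@H]1[C@@H](O)[C@@H](O)c2c(OCc3ccccc3)cc(OCc3ccccc3)c(Cc3c(OCc4ccccc4)c(C(=O)CCc4ccc(OCc5ccccc5)cc4)c(OCc4ccccc4)c(C)c3OC)c2O1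
A9 | alternative 3 | racemic 2-[2-formyl-3,5-bis(benzyloxy)-6-(ring D-methyl)phenoxy]-2-(4-methoxyphenyl)acetaldehyde with the benzyl-protected ring D ketone unit | COc1ccc(cc1)C(C=O)Oc1c(Cc2c(OCc3ccccc3)c(C(=O)CCc3ccc(OCc4ccccc4)cc3)c(OCc3ccccc3)c(C)c2OC)c(OCc2ccccc2)cc(OCc2ccccc2)c1C=O
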